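The earlier runs and the new flask were computed with made-up constants, and the scatter is random.

I read Wednesday's, Monday's and Sunday's flasks at 6.0 h, so I ask what fraction of J is left by then, not how much was made.

| flask | J | G | X | temperature | remark | time |
|---|---|---|---|---|---|---|
| autumn | 0.23 M | 0.253 M | 0.31 M | 32 °C | run made earlier |  |
| midnight | 0.23 M | 0.253 M | 0.69 M | 49 °C | run made earlier |  |
| winter | 0.23 M | 0.13 M | 0.46 M | 32 °C | run made earlier |  |
| Wednesday's | 0.23 M | 0.253 M | 0.460 M | 25 °C |  | 6.0 h |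
| Monday's | 0.23 M | 0.253 M | 0.460 M | 55 °C |  | 6.0 h |
| Sunday's | 0.23 M | 0.253 M | 0.460 M | 40 °C |  | 6.0 h |

| run | time / h | J / % | E / % | L / % | Z / % |
|---|---|---|---|---|---|
| autumn | 0.500 | 90 | 0 | 0 | 9 |
| autumn | 0.833 | 87 | 0 | 2 | 13 |
| autumn | 1.33 | 82 | 4 | 0 | 17 |
| autumn | 2.00 | 78 | 4 | 0 | 20 |
| autumn | 3.00 | 73 | 9 | 2 | 15 |
| autumn | 5.00 | 71 | 13 | 3 | 17 |
| autumn | 8.00 | 60 | 21 | 5 | 8 |
| midnight | 0.333 | 88 | 3 | 1 | 9 |
| midnight | 0.667 | 84 | 7 | 0 | 7 |
| midnight | 1.00 | 83 | 5 | 1 | 13 |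
| midnight | 1.33 | 79 | 13 | 0 | 6 |
| midnight | 1.50 | 73 | 14 | 7 | 8 |
| midnight | 2.00 | 71 | 18 | 2 | 6 |
| midnight | 2.50 | 69 | 20 | 7 | 6 |
| winter | 0.500 | 98 | 1 | 2 | 7 |
| winter | 1.00 | 91 | 4 | 1 | 10 |
| winter | 2.00 | 85 | 4 | 0 | 6 |
| winter | 4.00 | 85 | 7 | 0 | 12 |
| winter | 8.00 | 80 | 11 | 3 | 5 |

(each reading ± 2 percentage points)

- which of these there is most of at the end, counted by the J in it, Wednesday's (E / L / Z / J)
- which of these there is most of at the end, counted by the J in it, Monday's (E / L / Z / J)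
- which of these there is most of at the end, counted by the J in it, Sunday's (E / L / Z / J)
- final amount of the leader among these, as a percentage of the J charged, in Wednesday's
- final amount of the leader among these, as a percentage of the J charged, in Monday's
- final amount of the leader among these, as a percentage of the J charged, in Sunday's

- percentages count the J that a species holds: one L counts as two
- steps that have been proposed: J + G <-> Z; X + G <-> Q; J + Z -> L; Z <-> E; X <-> D

I skip the steep first readings and work from the later ones. In the autumn run J goes from 78 % at 2.00 h to 60 % at 8.00 h. The logarithm of that ratio over the time between gives the late loss rate, the share of the J present that goes per hour, an apparent first-order rate constant: 0.0437 h⁻¹. The midnight run, from 83 % at 1.00 h to 69 % at 2.50 h, gives 0.123 h⁻¹, faster, though it is hotter and holds more X, so this step is rough. Continuing the same logarithmic step per degree to Monday's 55 °C gives 0.177 h⁻¹. I start Monday's flask from the midnight reading at 1.00 h and multiply by the fraction left over the remaining hours, which leaves 34.2 % of J. At the end of the midnight run E, at 20 %, is the largest of the products, above Z and L, so I commit to E leading Monday's flask. The weak link is the constant share per hour, which treats the loss as one-way.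

The forecast gives J at 73 % for Wednesday's, J at 62 % for Sunday's and E at 47 % for Monday's, where it says “E narrowly leads, though this is uncertain”. It puts J at 42 in Monday's, above my figure.

    J + G ⇌ Z (K = 3.80 M⁻¹, k = 0.550 M⁻¹ h⁻¹, Ea = 66.0 kJ mol⁻¹, ΔH = −50.0 kJ mol⁻¹)
    X + G ⇌ Q (K = 1.20 M⁻¹, k = 0.550 M⁻¹ h⁻¹, Ea = 68.0 kJ mol⁻¹, ΔH = −2.00 kJ mol⁻¹)
    J + Z → L (k = 0.0650 M⁻¹ h⁻¹, Ea = 81.0 kJ mol⁻¹)
    Z ⇌ E (K = 15.0, k = 0.0650 h⁻¹, Ea = 106 kJ mol⁻¹, ΔH = −26.0 kJ mol⁻¹)
    X ⇌ D (K = 0.150, k = 0.0950 h⁻¹, Ea = 99.0 kJ mol⁻¹, ΔH = −28.0 kJ mol⁻¹)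
    (constants at 25 °C)

Wednesday's ends with J at 70.0 %, Sunday's with J at 59.7 %, and Monday's with J at 59.0 %, E holding 24.8 %. The difference in temperature is the main reason for the gap of 11 percentage points between Monday's J and Wednesday's. From 3.00 h on, Monday's J goes from 64.4 % at a late loss rate of 0.0288 h⁻¹, below 0.177 h⁻¹ and even below the autumn 0.0437 h⁻¹. Part of the reason is the way back from E to Z: without it, Monday's J ends at 34.8 %. Sunday's flask, over the same hours, loses J faster than Monday's, at 0.0550 h⁻¹.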